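The earlier runs and the new flask were generated by integration with constants of no real substance, noise included.

- The alder and larch runs differ only in how much reagent they got, and the flask you are asked about lies between them.

the same everywhere: free catalyst 0.16 mol%

|  | starting material | reagent | protic impurity | remark | time |
|---|---|---|---|---|---|
| alder | 0.050 M | 0.67 equiv | 0.015 M | run made earlier |  |
| larch | 0.050 M | 1.5 equiv | 0.015 M | run made earlier |  |
| maple | 0.075 M | 1 equiv | 0.015 M | run made earlier |  |
| flask | 0.050 M | 1.00 equiv | 0.0150 M |  | 25 min |

| run | time / min | open intermediate / % | target / % |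
|---|---|---|---|
| alder | 0.250 | 36.7 | 1.8 |
| alder | 0.500 | 45.7 | 3.2 |
| alder | 1.00 | 51.6 | 8.2 |
| alder | 2.00 | 48.5 | 9.5 |
| alder | 5.00 | 31.1 | 6.4 |
| alder | 10.0 | 15.0 | 1.6 |
| alder | 20.0 | 9.0 | 0.9 |
| larch | 0.250 | 39.4 | 4.0 |
| larch | 0.500 | 47.9 | 8.9 |
| larch | 1.00 | 48.0 | 14.4 |
| larch | 2.00 | 34.4 | 18.2 |
| larch | 5.00 | 5.3 | 6.7 |
| larch | 10.0 | 0 | 0.4 |
| larch | 20.0 | 0.6 | 0.4 |
| maple | 0.250 | 43.4 | 5.3 |
| maple | 0.667 | 52.6 | 13.0 |
| maple | 2.00 | 35.5 | 18.9 |
| maple | 6.00 | 3.8 | 6.2 |
| maple | 20.0 | 0 | 0.8 |

(readings scatter by 0.5 percentage points)



- time, not beyond 25 min, at which the flask holds most open intermediate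
- the amount of open intermediate, in percent of the starting material charged, at that time
- the first time at which open intermediate reaches 35 %, in the same percent, in min

- Fastest rung, filling: at 0.250 min alder already holds 36.7 % open intermediate and larch 39.4 %, although alder got 0.67 equiv of reagent and larch 1.5 equiv.
- Second rung, the top: at 1.00 min these runs read 51.6 % and 48.0 %, the highest reading of each, and now the reagent shows.
- Third rung, the drain: from 2.00 min to 5.00 min larch falls with a time constant of 1.60 min.
- Slowest rung, the tail: from 10.0 min to 20.0 min alder falls with a time constant of 19.6 min, longer than the larch drain.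
- The top stands before both drains, so I treat it as alder's reading with a small correction. Call s the reagent pull, the points of open intermediate lost at 1.00 min per equivalent of reagent added: 4.3 percentage points per equivalent.
- The flask, with 1.00 equiv, needs a correction of 1.4 points, far smaller than alder's reading, so I expect 50.2 % at that time.
- The forecast says 51 % at 0.9 min, 0.80 points above my estimate, with the asked amount reached at 0.21 min. One of its grounds is “Reagent mainly drives its removal”.

    starting material + free catalyst → free catalyst + open intermediate (k = 850 /M/s)
    free catalyst + open intermediate ⇌ catalyst intermediate (K = 170 /M, k = 320 /M/s)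
    reagent + catalyst intermediate → free catalyst + target (k = 64.0 /M/s)
    target → over-reaction product (k = 0.0160 /s)
    starting material + protic impurity → quenched substrate (k = 1.70 /M/s)

- The flask peaks at 50.6 % at 0.904 min and reaches the asked amount at 0.214 min; my estimate, made for 1.00 min, lies 0.40 points below that peak. At that best time 63.6 % of the catalyst charged in the flask sits as catalyst intermediate, the resting state of that moment, against 36.4 % as free catalyst. For a neighbour like the flask but charged with 0.250 equiv of reagent, s carried down from alder's top reading gives 53.4 %, but that neighbour's best is 57.8 %, higher by 4.4 points.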